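**Retrosynthetic overview**

- The C-methyl of the pendant lactone (ring E) comes from hydrogenation of an exo-methylene lactone. That lactone comes from a catalytic asymmetric 2-(ethoxycarbonyl)allylation and lactonisation of a pyrrole-2-carbaldehyde.
- Key disconnection: both C–N bonds of the pyrrole nitrogen. The azepine (ring A) closes by C=N condensation and the pyrrole (ring B) by N-alkylation, from an amino ketone and bromomalonaldehyde in one flask.
- The amino ketone comes from a nitrile and ketal on a cyclohexane (ring C) that already carries the cis-fused lactone (ring D, closed by C–O bond formation from an axial alkoxide).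
- Ring C is the bought quinone monoketal. It is desymmetrised by Cu-catalysed conjugate addition, then trans-ethylated, then reductively alkylated with (S)-lactate triflate, which supplies the lactone methyl stereocentre.
- Ring order: C (bought) → D → A and B together → E.

Assumption: the enantiomer of each chiral ligand (steps 1 and 8) that gives the drawn configuration is used; the sense of induction is taken by analogy and would be confirmed on a test run.

**Step 1**
Reactants: 1 4,4-dimethoxycyclohexa-2,5-dien-1-one; 2 4-iodobutanenitrile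
Product: 4 (R)-4-(2,2-dimethoxy-5-oxocyclohex-3-en-1-yl)butanenitrile, via bis(3-cyanopropyl)zinc 3 (not isolated)
Conditions: 2 (3.2 equiv), Et2Zn (1.6 equiv), CuI (0.3 mol%), neat, 50 °C, then vacuum; then 1, Cu(OTf)2 (2 mol%), (S,R,R)-BINOL bis(1-phenylethyl)amine phosphoramidite (4 mol%), PhMe, −25 °C; aq. NH4Cl; Et3N-washed SiO2
Reagents that add atoms: none
Why: Iodine–zinc exchange gives the functionalised dialkylzinc, and copper–phosphoramidite catalysed enantioselective conjugate addition desymmetrises the prochiral dienone, setting the future azepine ring-fusion carbon (R).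

**Step 2**
Reactants: 4 (R)-4-(2,2-dimethoxy-5-oxocyclohex-3-en-1-yl)butanenitrile
Product: 5 4-[(1R,6R)-6-ethyl-2,2-dimethoxy-5-oxocyclohex-3-en-1-yl]butanenitrile
Conditions: LiN(i-Pr)2 (1.05 equiv), THF, −78 °C; EtI (3 equiv), DMPU, −78 → −30 °C
Reagents that add atoms: iodoethane CCI
Why: Kinetic deprotonation can only occur at the saturated α-carbon (the γ-carbon is the ketal), and enolate alkylation takes place anti to the neighbouring cyanopropyl group, giving the trans ethyl stereocentre.

**Step 3**
Reactants: 6 ethyl (S)-lactate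
Product: 7 ethyl (S)-2-(trifluoromethylsulfonyloxy)propanoate
Conditions: Tf2O (1.05 equiv), 2,6-lutidine (1.1 equiv), CH2Cl2, −78 → 0 °C; used fresh
Reagents that add atoms: trifluoromethanesulfonic anhydride O=S(=O)(OS(=O)(=O)C(F)(F)F)C(F)(F)F
Why: O-sulfonylation of the chiral-pool alcohol proceeds with retention and gives a secondary electrophile that reacts by clean SN2.

**Step 4**
Reactants: 5 4-[(1R,6R)-6-ethyl-2,2-dimethoxy-5-oxocyclohex-3-en-1-yl]butanenitrile; 7 ethyl (S)-2-(trifluoromethylsulfonyloxy)propanoate
Product: 8 ethyl (2S)-2-[(3R,4R)-4-(3-cyanopropyl)-3-ethyl-5,5-dimethoxy-2-oxocyclohexyl]propanoate (both epimers at ring C1)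
Conditions: Li[HB(sec-Bu)3] (1.05 equiv), THF, −78 °C; then 7 (1.3 equiv), −78 → −30 °C; H2O
Reagents that add atoms: none
Why: Conjugate reduction of the β-unsubstituted enone gives a regiodefined enolate (reductive alkylation), and its SN2 attack on the lactate triflate inverts that carbon, which fixes the lactone methyl stereocentre as S.

**Step 5**
Reactants: 8 ethyl (2S)-2-[(3R,4R)-4-(3-cyanopropyl)-3-ethyl-5,5-dimethoxy-2-oxocyclohexyl]propanoate
Product: 10 4-[(3S,3aR,6R,7R,7aR)-7-ethyl-5,5-dimethoxy-3-methyl-2-oxooctahydro-1-benzofuran-6-yl]butanenitrile, via hydroxy ester 9 (not isolated)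
Conditions: DBU (0.2 equiv), THF, 25 °C; then Li[HB(sec-Bu)3] (1.3 equiv), −78 → 0 °C; H2O
Reagents that add atoms: none
Why: Base equilibration gives the all-equatorial 2,6-cis ketone (the non-epimerisable cyanopropyl carbon holds the absolute configuration), the bulky hydride attacks equatorially to give the axial alkoxide, and this lactonises onto the cis ester to close the cis-fused ring D by C–O bond formation.

**Step 6**
Reactants: 10 4-[(3S,3aR,6R,7R,7aR)-7-ethyl-5,5-dimethoxy-3-methyl-2-oxooctahydro-1-benzofuran-6-yl]butanenitrile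
Product: 12 (3S,3aR,6R,7R,7aR)-6-(4-aminobutyl)-7-ethyl-3-methylhexahydro-1-benzofuran-2,5-dione hydrochloride, via amino ketal hydrochloride 11 (not isolated)
Conditions: H2 (3 atm), PtO2 (5 mol%), HCl (1.2 equiv) in MeOH, 25 °C; filter; then 1 M aq. HCl–THF, 25 °C
Reagents that add atoms: hydrogen chloride Cl; water O
Why: Nitrile hydrogenation in acid gives the primary ammonium salt without secondary-amine formation, and the ketal is hydrolysed only after the catalyst is removed, so the ketone is never exposed to reductive amination.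

**Step 7**
Reactants: 12 (3S,3aR,6R,7R,7aR)-6-(4-aminobutyl)-7-ethyl-3-methylhexahydro-1-benzofuran-2,5-dione hydrochloride
Product: 14 tetracyclic pyrrole-2-carbaldehyde (the target skeleton with CHO in place of the pendant lactone), via cyclic imine 13 (not isolated)
Conditions: NaOAc (3 equiv), 4 Å MS, AcOH–PhMe 1:4, 60 °C, 2 h; then BrCH(CHO)2 (1.3 equiv), 60 °C
Reagents that add atoms: bromomalonaldehyde O=CC(Br)C=O
Why: Proposed new method: the tethered amine first condenses with the ring ketone to the seven-membered ketimine 13; its less substituted enamine tautomer then condenses reversibly (Knoevenagel type) with one formyl group of bromomalonaldehyde, while addition at the ring-fusion α-carbon cannot dehydrate and reverts; the imine nitrogen then displaces bromide from the now sp3 α-bromo aldehyde carbon in a 5-exo-tet closure and proton loss aromatises to the 2-formylpyrrole, so rings A and B both arise by C–N bond formation in one flask and the aldehyde for ring E is installed at the same time; the epimerisable ring-fusion carbon stays trans to ethyl because the cis epimer would place the chain 1,3-diaxial to the lactone C–O bond; the closest known reaction types are the Hantzsch thiazole and imidazo[1,2-a]pyridine-3-carbaldehyde syntheses with bromomalonaldehyde, the Tschitschibabin annulation of 2-alkyl cyclic imines with α-halo carbonyl compounds and the Knorr enamine condensation.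

**Step 8**
Reactants: 14 tetracyclic pyrrole-2-carbaldehyde
Product: 16 exo-methylene lactone (the target with C=CH2 in place of CH–CH3 in the pendant lactone; carbinol carbon S), via silyl ether 15 (not isolated)
Conditions: CH2=C(CH2Br)CO2Et (1.5 equiv), CrCl2 (10 mol%), chiral carbazole bis(oxazoline) ligand (12 mol%), Mn powder (2 equiv), Me3SiCl (1.5 equiv), i-Pr2NEt (0.3 equiv), THF, 25 °C; then Bu4NF, THF, 0 °C
Reagents that add atoms: ethyl 2-(bromomethyl)acrylate C=C(CBr)C(=O)OCC
Why: Catalytic asymmetric Nozaki–Hiyama–Kishi 2-(alkoxycarbonyl)allylation sets the remote carbinol centre (S) under ligand control, and desilylation releases the alkoxide, which closes ring E without acid, so the pyrrolyl carbinol is not ionised.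

**Step 9**
Reactants: 16 exo-methylene lactone
Product: 17 bisdehydroneotuberostemonine
Conditions: H2 (1 atm), 5% Rh on Al2O3, EtOAc, 25 °C
Reagents that add atoms: none
Why: Heterogeneous hydrogenation delivers H2 to the exocyclic alkene from the face opposite the pyrrolyl substituent, giving the cis (S) methyl lactone; rhodium is chosen to avoid hydrogenolysis of the pyrrolylic C–O bond.

**Compound list**

1 | 4,4-dimethoxycyclohexa-2,5-dien-1-one | COC1(OC)C=CC(=O)C=C1 | starting material
2 | 4-iodobutanenitrile | N#CCCCI | starting material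
3 | bis(3-cyanopropyl)zinc | N#CCCC[Zn]CCCC#N | intermediate (not isolated)
4 | (R)-4-(2,2-dimethoxy-5-oxocyclohex-3-en-1-yl)butanenitrile | N#CCCC[C@@H]1CC(=O)C=CC1(OC)OC | intermediate
5 | 4-[(1R,6R)-6-ethyl-2,2-dimethoxy-5-oxocyclohex-3-en-1-yl]butanenitrile (ethyl trans to the cyanopropyl chain) | CC[C@H]1C(=O)C=CC(OC)(OC)[C@@H]1CCCC#N | intermediate
6 | ethyl (S)-lactate | C[C@H](O)C(=O)OCC | starting material
7 | ethyl (S)-2-(trifluoromethylsulfonyloxy)propanoate | C[C@H](OS(=O)(=O)C(F)(F)F)C(=O)OCC | intermediate
8 | ethyl (2S)-2-[(3R,4R)-4-(3-cyanopropyl)-3-ethyl-5,5-dimethoxy-2-oxocyclohexyl]propanoate, both epimers at ring C1 | CC[C@H]1C(=O)C([C@H](C)C(=O)OCC)CC(OC)(OC)[C@@H]1CCCC#N | intermediate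
9 | ethyl (2S)-2-[(1R,2R,3R,4R)-4-(3-cyanopropyl)-3-ethyl-2-hydroxy-5,5-dimethoxycyclohexyl]propanoate (formed as its lithium alkoxide) | CC[C@H]1[C@@H](O)[C@@H]([C@H](C)C(=O)OCC)CC(OC)(OC)[C@@H]1CCCC#N | intermediate (not isolated)
10 | 4-[(3S,3aR,6R,7R,7aR)-7-ethyl-5,5-dimethoxy-3-methyl-2-oxooctahydro-1-benzofuran-6-yl]butanenitrile | CC[C@H]1[C@H]2OC(=O)[C@@H](C)[C@H]2CC(OC)(OC)[C@@H]1CCCC#N | intermediate
11 | (3S,3aR,6R,7R,7aR)-6-(4-aminobutyl)-7-ethyl-5,5-dimethoxy-3-methylhexahydro-1-benzofuran-2(3H)-one hydrochloride | CC[C@H]1[C@H]2OC(=O)[C@@H](C)[C@H]2CC(OC)(OC)[C@@H]1CCCC[NH3+].[Cl-] | intermediate (not isolated)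
12 | (3S,3aR,6R,7R,7aR)-6-(4-aminobutyl)-7-ethyl-3-methylhexahydro-1-benzofuran-2,5-dione hydrochloride | CC[C@H]1[C@H]2OC(=O)[C@@H](C)[C@H]2CC(=O)[C@@H]1CCCC[NH3+].[Cl-] | intermediate
13 | tricyclic lactone imine: seven-membered C=N ring closed between the amine and the ring ketone of 12, stereocentres unchanged | CC[C@H]1[C@H]2OC(=O)[C@@H](C)[C@H]2CC(=N3)[C@@H]1CCCC3 | intermediate (not isolated)
14 | tetracyclic pyrrole-2-carbaldehyde: the target skeleton with CHO in place of the pendant lactone (ethyl carbon R, lactone CH–O carbon R, lactone α-carbon S, lactone β-carbon S, azepine ring-fusion carbon R) | CC[C@H]1[C@H]2OC(=O)[C@@H](C)[C@H]2c2cc(C=O)n3c2[C@@H]1CCCC3 | intermediate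
15 | trimethylsilyl ether of the (S)-homoallylic alcohol from 14 and the 2-(ethoxycarbonyl)allyl unit | CC[C@H]1[C@H]2OC(=O)[C@@H](C)[C@H]2c2cc([C@@H](O[Si](C)(C)C)CC(=C)C(=O)OCC)n3c2[C@@H]1CCCC3 | intermediate (not isolated)
16 | exo-methylene lactone: the target with C=CH2 in place of CH–CH3 in the pendant lactone, carbinol carbon S | CC[C@H]1[C@H]2OC(=O)[C@@H](C)[C@H]2c2cc([C@@H]3CC(=C)C(=O)O3)n3c2[C@@H]1CCCC3 | intermediate
17 | bisdehydroneotuberostemonine | CC[C@H]1[C@H]2OC(=O)[C@@H](C)[C@H]2c2cc([C@@H]3C[C@H](C)C(=O)O3)n3c2[C@@H]1CCCC3 | target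

**Step count and risks**

Total step count: 9. Longest linear sequence: 8 (steps 1, 2, 4, 5, 6, 7, 8, 9); step 3 is a one-step side branch.

Three steps most likely to fail:

Step 7, the proposed new annulation. The risks are salt formation between the basic imine and the acidic dialdehyde, and condensation at the wrong α-carbon. The fallback uses known chemistry, sets out from 12 and comes back at 14. Compound 12 is closed to imine 13 as above and heated with aqueous chloroacetaldehyde (NaHCO3, EtOH, 60 °C), the Tschitschibabin-type annulation of 2-alkyl cyclic imines with α-halo aldehydes, which gives the α-unsubstituted pyrrole F7. Vilsmeier–Haack formylation (POCl3, DMF, 0 °C) at its only free α-position goes through the iminium chloride F8, and hydrolysis with aqueous NaOAc gives 14. This costs one more step.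

Step 4, the reductive alkylation. The hydride may add 1,2, or the enolate may eliminate or O-alkylate the secondary triflate. The fallback sets out from 5 and comes back at 10. The enone double bond of 5 is hydrogenated (H2 1 atm, 5% Pd on C, EtOAc) to the saturated ketone F1. LiN(i-Pr)2 at −78 °C forms the less substituted enolate, which is alkylated with methyl bromoacetate to the keto ester F2. DBU and then Li[HB(sec-Bu)3], as in step 5, give the unmethylated lactone F3. LiN(SiMe3)2 and [Me2N=CH2]I give the Mannich base F4, MeI gives its methiodide F5, and NaHCO3 gives the α-methylene lactone F6. Hydrogenation (H2, Pd on C) from the convex face of the cis-fused bicycle gives 10. This costs three more steps.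

Step 8, the ligand-controlled allylation. The aldehyde is electron-rich and the new centre is remote from the others. The fallback sets out from 14 and comes back at 16. Unselective Barbier allylation (Zn dust, CH2=C(CH2Br)CO2Et, aq. NH4Cl–THF) gives the hydroxy ester F9 as both carbinol epimers. MnO2 oxidises it to the pyrrolyl ketone F10. Reduction with (R)-2-methyl-CBS-oxazaborolidine and catecholborane (pyrrolyl as the large group) gives the (S)-hydroxy ester F11, which closes to 16 with catalytic DBU. Here the carbinol centre is set by ketone reduction instead of C–C bond formation.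

**Further compounds**

F1 | step 4 | 4-[(1R,2R)-2-ethyl-6,6-dimethoxy-3-oxocyclohexyl]butanenitrile | CC[C@H]1C(=O)CCC(OC)(OC)[C@@H]1CCCC#N
F2 | step 4 | methyl 2-[4-(3-cyanopropyl)-3-ethyl-5,5-dimethoxy-2-oxocyclohexyl]acetate, all-equatorial isomer | CC[C@H]1C(=O)[C@@H](CC(=O)OC)CC(OC)(OC)[C@@H]1CCCC#N
F3 | step 4 | 3-demethyl analogue of lactone 10 | CC[C@H]1[C@H]2OC(=O)C[C@H]2CC(OC)(OC)[C@@H]1CCCC#N
F4 | step 4 | 3-(dimethylaminomethyl) derivative of F3 (Mannich base) | CC[C@H]1[C@H]2OC(=O)C(CN(C)C)[C@H]2CC(OC)(OC)[C@@H]1CCCC#N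
F5 | step 4 | trimethylammonium iodide from F4 | CC[C@H]1[C@H]2OC(=O)C(C[N+](C)(C)C)[C@H]2CC(OC)(OC)[C@@H]1CCCC#N.[I-]
F6 | step 4 | 3-methylene analogue of lactone 10 | CC[C@H]1[C@H]2OC(=O)C(=C)[C@H]2CC(OC)(OC)[C@@H]1CCCC#N
F7 | step 7 | tetracyclic pyrrole with H in place of the CHO of 14 | CC[C@H]1[C@H]2OC(=O)[C@@H](C)[C@H]2c2ccn3c2[C@@H]1CCCC3
F8 | step 7 | dimethyliminium chloride of aldehyde 14 | CC[C@H]1[C@H]2OC(=O)[C@@H](C)[C@H]2c2cc(C=[N+](C)C)n3c2[C@@H]1CCCC3.[Cl-]
F9 | step 8 | ethyl 4-hydroxy-2-methylene-4-(pyrrolyl)butanoate from 14, both carbinol epimers | CC[C@H]1[C@H]2OC(=O)[C@@H](C)[C@H]2c2cc(C(O)CC(=C)C(=O)OCC)n3c2[C@@H]1CCCC3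
F10 | step 8 | ethyl 2-methylene-4-oxo-4-(pyrrolyl)butanoate from F9 | CC[C@H]1[C@H]2OC(=O)[C@@H](C)[C@H]2c2cc(C(=O)CC(=C)C(=O)OCC)n3c2[C@@H]1CCCC3
F11 | step 8 | (S)-carbinol epimer of F9 | CC[C@H]1[C@H]2OC(=O)[C@@H](C)[C@H]2c2cc([C@@H](O)CC(=C)C(=O)OCC)n3c2[C@@H]1CCCC3
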